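(The data are calculated for an exercise; noise was put on by code.)

If bis adduct is still a small part of what has formed, the share of mono adduct hangs on one number, κc, with κ the ratio of rate constants defined below and c the fraction of substrate charged that has reacted. We take both additions to use partner, so partner and time cancel when their rates are divided. Mono adduct is made and used up at once, so with [substrate] frozen at its charge and m the mono adduct as a fraction of substrate charged, dm/dc = 1 − κm. To lowest order in κc, what has gone past mono adduct over mono adduct is then κc/2, and the share is 1/(1 + κc/2).

common to all: substrate 0.25 M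
- west: partner 0.18 M; temperature 80 °C; run made earlier
- south-west: partner 0.39 M; temperature 102 °C; run made earlier
- delta: partner 0.263 M; temperature 70 °C; time 4.0 h
- eta: partner 0.263 M; temperature 110 °C; time 4.0 h
- beta: partner 0.263 M; temperature 90 °C; time 4.0 h

west run (percent of the substrate charged)

| time / h | mono adduct / % | bis adduct / % |
|---|---|---|
| 0.833 | 2.7 | 0 |
| 1.50 | 3.8 | 1.4 |
| 2.50 | 6.0 | 0 |
| 3.00 | 9.8 | 2.5 |

south-west run (percent of the substrate charged)

| time / min | mono adduct / % | bis adduct / % |
|---|---|---|
| 8.00 | 5.5 | 0 |
| 20.0 | 9.3 | 3.4 |
| 40.0 | 11.5 | 5.8 |
| 60.0 | 11.7 | 7.9 |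

(readings scatter by 1 percentage point)

The west run's last reading, 9.8% mono adduct and 2.5% bis adduct, with c taken as their sum, gives the selectivity factor, the second addition's rate constant over the first's, as a reading: κ = 4.15. It is rough, since each reading is good to 1 percentage point.

So we need c. West reached 12.3% in 3.00 h, and south-west reached 12.7% in 20.0 min. Per unit of [partner], south-west is therefore 4.29 times faster. Spread evenly over the temperature gap, that is a factor 1.94 from 70 °C to 80 °C. Scaling west to delta's partner and time gives a conversion of 12.4%, so with κ carried over unchanged our share for delta is 79.5%.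

But the same scaling puts beta at 46.4%, above south-west's last 19.6%, where the share read 59.7%. There [substrate] is not frozen, so for beta and hotter eta we claim only that they lie below delta.

- the flask with the highest share of mono adduct in all that became mono adduct or bis adduct or tris adduct or tetra adduct ("all alike" if they lie within 1.5 percentage points) (delta / eta / beta / all alike)
- share of mono adduct in all that became mono adduct or bis adduct or tris adduct or tetra adduct, delta
- share of mono adduct in all that became mono adduct or bis adduct or tris adduct or tetra adduct, eta
- share of mono adduct in all that became mono adduct or bis adduct or tris adduct or tetra adduct, beta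

The forecast names delta, with 84% for delta, above our figure, 38% for eta and 58% for beta: “The share of mono adduct depends on how far the reaction has progressed”.

The flasks give 80.1% for delta, 43.8% for eta and 51.9% for beta, so delta stands highest.

    partner → decomposed reagent (k = 0.00132 min⁻¹, Ea = 110 kJ mol⁻¹)
    partner + bis adduct → tris adduct + released group (k = 0.0279 M⁻¹ min⁻¹, Ea = 80.0 kJ mol⁻¹)
    partner + tris adduct → tetra adduct + released group (k = 0.00461 M⁻¹ min⁻¹, Ea = 77.0 kJ mol⁻¹)
    partner + mono adduct → bis adduct + released group (k = 0.0338 M⁻¹ min⁻¹, Ea = 76.0 kJ mol⁻¹)
    substrate + partner → mono adduct + released group (k = 0.00734 M⁻¹ min⁻¹, Ea = 68.0 kJ mol⁻¹)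
    (constants at 90 °C)

Delta keeps 89% of its substrate at 4.00 h. Its conversion of 10.8% with κ = 4.15 gives a share of 81.7%. The neighbour with 0.16 M partner holds 6.75% of its substrate as adducts at 4.00 h, for which κ gives 87.7%; that flask stands at 87.2%.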